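The constants are assumed, and the outcome is calculated.

The question was how much target this flask held at the reading, and whether faster transfer or a higher saturation would raise it more.

starting material 2.0 M; gas phase 200 mM (held); protic impurity 0.0400 M; time 2.0 min

    gas phase ⇌ dissolved gas, rate k1*(csat - [dissolved gas]) (k1 = 15 s⁻¹, csat = 200 mM)
    starting material + dissolved gas → target (k2 = 0.056 L mol⁻¹ s⁻¹)
    starting material + protic impurity → quenched substrate (k3 = 0.37 L mol⁻¹ s⁻¹)
    dissolved gas ⇌ dormant form (K4 = 150, k4 = 0.10 s⁻¹)
    dissolved gas + target → over-reacted product (k5 = 0.0034 L mol⁻¹ s⁻¹)

- at the start none of the gas is dissolved
- run time (flask): 2.0 min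

- how much target there is at 2.0 min, in percent of the starting material charged
- the change that raises the amount of target at 2.0 min, in percent of the starting material charged most ("none" if none brings more than 2 percentage points) (grey / ochre / none)
- amount of target at 2.0 min, in percent of the starting material charged, after ochre

- grey: doubling the transfer coefficient of step 1, all else as stated
- ochre: doubling the saturation concentration of gas phase, all else as stated

In the first instants of the flask I watched the gas. Transfer at 15 s⁻¹ outran the two drains on dissolved gas, 0.10 s⁻¹ into the dormant form and 0.112 s⁻¹ into the starting material, so I held its level at 98.6% of saturation. The starting material then fell pseudo-first-order at 0.663 min⁻¹. The protic impurity reacted far faster, at 44.4 min⁻¹, so it took 2.00% of the charge at the outset and left f = 98.0%.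

For the middle of the run I divided the rate of step 5 by that of step 2. Dissolved gas cancelled and time dropped out, leaving target over starting material times the selectivity factor σ = k5/k2 = 0.0607, the ratio of the constants by which a target molecule and a starting material molecule take up gas. With x the part of f still unreacted, target = f·(x^σ − x)/(1 − σ), whatever the gas level.

At the end of the flask, x = 0.266, so I reckoned starting material at 26.1% and target at 68.5%. That put step 5 at 0.160 of the rate of step 2 by my reckoning. Ochre doubles the gas level and with it the uptake by starting material but leaves σ as it was, so I reckoned x = 0.0706 and target at 81.5%. Grey lifts the level to 99.3% of saturation, against 98.6% before, so I chose ochre.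

The forecast, on the grounds that “The dissolved gas therefore sits at a quasi-steady level”, gave 68.6%, ochre and 81.5%. The simulation gave 68.6% and, after ochre, 81.5%, a gain of 13 percentage points against 0.16 points for grey.

With no clock at all, the flask's reading of 25.9% starting material put through σ gave 68.7% target, and the flask held 68.6%. The neighbour flask, read at 50 s with all amounts held, had 56.4% starting material left, so x was 0.575 and the same σ gave 40.9% target. That neighbour flask held 40.9% target.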